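Radermachol is cut at two furan bonds: C3–C4, also a bond of the seven-membered ring, and O–C2. Furan C3 is flanked by the tropone carbonyl and furan C2, both at the acyl level. Furan C4 and C5 are C3 and C4 of a 1,4-dioxygenated naphthalene ring carrying the aroyl bridge on C2. The core hides a β-diketone carbon facing an acylquinone. Anodic oxidation of hydroquinone 11, a 2-aroylnaphthalene-1,4-diol whose benzoyl ring bears an ortho C(O)CH2C(O)CH=CMe2 chain, should unmask the quinone, close the seven-membered ring by Michael addition at C3 and the furan through the C4 hydroxyl, in one operation.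

Key step: step 5

Remark on locants: naphthalene atoms are numbered as in the name of 11 (aroyl group on C2). The only free quinone carbon is then C3, the oxygen that ends in the furan is the one on C4 (neighbour of C3), and the C1 oxygen, next to the aroyl group, ends as the chelated carbonyl oxygen of 15.

Remark on tautomers: β-diketones 9 to 12 are drawn in the diketo form although they should be largely enolised. Compound 15 is drawn as in the target SMILES and 14 is its naphthol tautomer.

Step 1
Reactants: 1 naphthalene-1,4-diol
Product: 2 1,4-bis(methoxymethoxy)naphthalene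
Conditions: NaH (2.4 equiv), MOMCl (2.4 equiv), DMF, 0 °C to rt, argon
Reagents that add atoms: chloromethyl methyl ether, COCCl
Why: Williamson-type O-alkylation of both naphtholate oxygens by a reactive α-chloro ether should be fast under argon, and it installs an acetal that survives organolithium and enolate chemistry and directs the lithiation of step 2.

Step 2
Reactants: 2 1,4-bis(methoxymethoxy)naphthalene; 3 phthalic anhydride
Product: 5 2-[1,4-bis(methoxymethoxy)naphthalene-2-carbonyl]benzoic acid, via aryllithium 4 (not isolated)
Conditions: n-BuLi (1.1 equiv), TMEDA (1.1 equiv), THF, 0 °C, 1 h; cannulated into 3 (1.5 equiv), THF, −78 °C; 1 M HCl to pH 4, 0 °C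
Reagents that add atoms: n-butyllithium, [Li]CCCC (only the lithium of intermediate 4)
Why: Directed ortho-metalation next to an OMOM group (C2 and C3 of 2 are equivalent by symmetry) followed by opening of a cyclic anhydride by the aryllithium is a standard way to 2-aroylbenzoic acids, and inverse addition to excess anhydride at −78 °C should hold back a second addition to the new ketone.

Step 3
Reactants: 5 2-[1,4-bis(methoxymethoxy)naphthalene-2-carbonyl]benzoic acid; 6 4-methylpent-3-en-2-one (mesityl oxide)
Product: 9 1-{2-[1,4-bis(methoxymethoxy)naphthalene-2-carbonyl]phenyl}-5-methylhex-4-ene-1,3-dione, via acyl imidazolide 7 (not isolated), via lithium dienolate 8 (not isolated)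
Conditions: 5, CDI (1.1 equiv), THF, rt, 1 h; added to 8 [from 6 (3.3 equiv), LiN(i-Pr)2 (3.2 equiv), THF, −78 °C, 45 min], −78 °C, 1 h; AcOH, −78 °C
Reagents that add atoms: 1,1'-carbonyldiimidazole, O=C(n1ccnc1)n1ccnc1 (only the imidazolyl group of intermediate 7); lithium diisopropylamide, [Li]N(C(C)C)C(C)C (only the lithium of intermediate 8)
Why: Crossed Claisen-type C-acylation of the kinetic, cross-conjugated lithium dienolate of an enone by an acyl imidazole is known chemistry in which the excess of 8 takes up the imidazole N–H and the acidic product, the acyl imidazole should be far more electrophilic than the electron-rich diaryl ketone with ortho groups on both rings, and the product stays a chelated lithium diketonate until the cold acid quench.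

Step 4
Reactants: 9 1-{2-[1,4-bis(methoxymethoxy)naphthalene-2-carbonyl]phenyl}-5-methylhex-4-ene-1,3-dione
Product: 11 1-[2-(1,4-dihydroxynaphthalene-2-carbonyl)phenyl]-5-methylhex-4-ene-1,3-dione, via bis(trimethylsilyl) ether 10 (not isolated)
Conditions: Me3SiOTf (5 equiv), 2,2'-bipyridyl (7 equiv), MeCN, 0 °C to rt, argon; degassed H2O, rt; degassed sodium phosphate buffer (pH 7) work-up, short silica plug under argon, used at once
Reagents that add atoms: trimethylsilyl trifluoromethanesulfonate, C[Si](C)(C)OS(=O)(=O)C(F)(F)F (only the silyl groups of intermediate 10)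
Why: The silyl triflate/2,2'-bipyridyl cleavage of aromatic MOM ethers (silylation of the acetal, transfer of the methoxymethyl group to bipyridyl, hydrolysis of the aryl silyl ethers and of any silylated enol by water) is a known, nearly neutral and alcohol-free deprotection, so it should spare the enone–diketone chain from acid-induced oxa-Michael closure, the diaryl ketone from aldol condensation and the C4 hydroxyl from the etherification that naphthalene-1,4-diols suffer in acidic alcohols.

Step 5
Reactants: 11 1-[2-(1,4-dihydroxynaphthalene-2-carbonyl)phenyl]-5-methylhex-4-ene-1,3-dione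
Product: 15 radermachol, via acylquinone 12 (not isolated), via Michael adduct 13 (not isolated), via naphthol tautomer 14 (not isolated)
Conditions: graphite-felt anode, Pt cathode, divided cell, anode potential held about 0.1 V beyond the first anodic peak of 11 (set by cyclic voltammetry in the same medium), 2.0–2.1 F/mol, MeCN/H2O 3:1, NaOAc/AcOH 0.1 M each, argon, rt; then anolyte at 40 °C until furan closure is complete
Reagents that add atoms: none
Why: Proposed new method: at the carbon anode 11 gives up two electrons and two protons to form acylquinone 12, whose single unsubstituted quinone carbon C3 is β to both the C1 quinone carbonyl and the aroyl carbonyl and is attacked by the enolised diketone carbon held over it by the ortho-phenylene tether (7-endo-trig Michael addition, seven-membered ring), after which enolisation restores the aromatic hydroquinone ring in 13. The C4 hydroxyl, the one beside the new C–C bond, then adds to the exocyclic 3-methylbut-2-enoyl carbonyl (5-exo-trig) and loss of water gives the furan of 14, which rests as its chelated tautomer 15; the C1 hydroxyl is out of reach, and the in-ring carbonyl cannot serve because that furan would be bridged across the seven-membered ring. The closest known reaction type is the anodic oxidation of hydroquinones and catechols in buffered aqueous acetonitrile in the presence of 1,3-dicarbonyl compounds, an intermolecular benzofuran synthesis by Michael addition and ring closure; the tethered version and the seven-membered ring are new. No stereocentre has to be controlled, because the one sp3 carbon of 13 becomes furan C3. The step needs conjugate addition to outrun both the five-ring aldol closure of the diketone onto the diaryl ketone and the addition of water to 12, which the weakly acidic buffer, the hydrogen bond from the C1 hydroxyl that deactivates that ketone in 11 and the intramolecular delivery to a doubly activated carbon should secure. It also needs the oxidation to stop after two electrons, which potential control, the charge limit, the higher oxidation potential expected for the acylated naphthol 15 and the reduction of any over-oxidised 13 by remaining 11 should secure.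

Compound list
1 | naphthalene-1,4-diol | Oc1ccc(O)c2ccccc12 | starting material
2 | 1,4-bis(methoxymethoxy)naphthalene | COCOc1ccc(OCOC)c2ccccc12 | intermediate
3 | phthalic anhydride | O=C1OC(=O)c2ccccc12 | starting material
4 | [1,4-bis(methoxymethoxy)naphthalen-2-yl]lithium | [Li]c1cc(OCOC)c2ccccc2c1OCOC | intermediate
5 | 2-[1,4-bis(methoxymethoxy)naphthalene-2-carbonyl]benzoic acid | COCOc1cc(C(=O)c2ccccc2C(=O)O)c(OCOC)c2ccccc12 | intermediate
6 | 4-methylpent-3-en-2-one (mesityl oxide) | CC(C)=CC(C)=O | starting material
7 | {2-[1,4-bis(methoxymethoxy)naphthalene-2-carbonyl]phenyl}(1H-imidazol-1-yl)methanone | COCOc1cc(C(=O)c2ccccc2C(=O)n2ccnc2)c(OCOC)c2ccccc12 | intermediate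
8 | lithium 4-methylpenta-1,3-dien-2-olate | [Li]OC(=C)C=C(C)C | intermediate
9 | 1-{2-[1,4-bis(methoxymethoxy)naphthalene-2-carbonyl]phenyl}-5-methylhex-4-ene-1,3-dione | COCOc1cc(C(=O)c2ccccc2C(=O)CC(=O)C=C(C)C)c(OCOC)c2ccccc12 | intermediate
10 | 1-{2-[1,4-bis(trimethylsilyloxy)naphthalene-2-carbonyl]phenyl}-5-methylhex-4-ene-1,3-dione | CC(C)=CC(=O)CC(=O)c1ccccc1C(=O)c1cc(O[Si](C)(C)C)c2ccccc2c1O[Si](C)(C)C | intermediate
11 | 1-[2-(1,4-dihydroxynaphthalene-2-carbonyl)phenyl]-5-methylhex-4-ene-1,3-dione | CC(C)=CC(=O)CC(=O)c1ccccc1C(=O)c1cc(O)c2ccccc2c1O | intermediate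
12 | 1-[2-(1,4-dioxo-1,4-dihydronaphthalene-2-carbonyl)phenyl]-5-methylhex-4-ene-1,3-dione | CC(C)=CC(=O)CC(=O)c1ccccc1C(=O)C1=CC(=O)c2ccccc2C1=O | intermediate
13 | tetracyclic Michael adduct: naphthalene-1,4-diol whose C2 and C3 are bridged by C(=O)–(1,2-phenylene)–C(=O)–CH[C(=O)CH=CMe2], the CH bonded to C3 (racemic, enolisable centre, lost in the next event) | CC(C)=CC(=O)C1C(=O)c2ccccc2C(=O)c2c(O)c3ccccc3c(O)c21 | intermediate
14 | naphthol tautomer of radermachol: 5-hydroxy-2-(2-methylprop-1-en-1-yl)naphtho[1,2-b]furan whose C3 and C4 are bridged by C(=O)–(1,2-phenylene)–C(=O) | CC(C)=Cc1oc2c3ccccc3c(O)c3c2c1C(=O)c1ccccc1C3=O | intermediate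
15 | radermachol (carbonyl on former naphthalene C1, enol on the neighbouring bridge carbon) | CC(C)=Cc1oc2c3c(c(O)c4ccccc4c(=O)c13)C(=O)c1ccccc1-2 | target

Total step count: 5. Longest linear sequence: 5 (1, 2, 5, 9, 11, 15).

Steps most likely to fail

1. Step 5.

The seven-membered transition state may be too slow. Water or acetate could then add to the quinone, the diketone could close onto the diaryl ketone by five-ring aldol condensation, redox exchange could lead to over-oxidation, or a film could foul the anode.

The fallback reverses the order of ring construction and uses known reactions only: the furan is made first by intermolecular chemistry, and the seven-membered ring is closed last by acylation. It sets out from 5 (and from 8 for the nucleophile) and comes back at 14, the tautomer of 15.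

- K2CO3 and MeI in DMF convert 5 by carboxylate alkylation to methyl 2-[1,4-bis(methoxymethoxy)naphthalene-2-carbonyl]benzoate F1.
- (NH4)2Ce(NO3)6 in MeCN/H2O at 0 °C (oxidative dealkylation of a hydroquinone diether) gives methyl 2-(1,4-dioxo-1,4-dihydronaphthalene-2-carbonyl)benzoate F2.
- Dienolate 8, made from 6 as in step 3, is trapped with Me3SiCl as 4-methyl-2-(trimethylsilyloxy)penta-1,3-diene F3.
- F3 adds to C3 of F2 in CH2Cl2 at −78 °C. This is a Mukaiyama–Michael addition to a 2-acyl-1,4-naphthoquinone, a known entry to naphtho[1,2-b]furans. The inward methyl group at the diene terminus disfavours the s-cis form needed for cycloaddition.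
- Mild desilylation gives methyl 2-[1,4-dihydroxy-3-(4-methyl-2-oxopent-3-en-1-yl)naphthalene-2-carbonyl]benzoate F4.
- Catalytic p-TsOH in warm toluene closes the furan by cyclodehydration through the C4 hydroxyl to methyl 2-[5-hydroxy-2-(2-methylprop-1-en-1-yl)naphtho[1,2-b]furan-4-carbonyl]benzoate F5.
- LiOH in aqueous THF gives 2-[5-hydroxy-2-(2-methylprop-1-en-1-yl)naphtho[1,2-b]furan-4-carbonyl]benzoic acid F6.
- (CF3CO)2O in CH2Cl2 at 0 °C closes the seven-membered ring by intramolecular Friedel–Crafts acylation of the free furan C3, which gives 14 and hence 15.

2. Step 3.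

The lithium dienolate may add to the diaryl ketone, with lactone closure onto the activated carboxyl group. Other risks are O-acylation, proton transfer that stops the acylation halfway, and five-ring aldol closure of the product enolate on warming.

The fallback builds the diketone from soft magnesium enolates that ignore ketones. It sets out from 5 (activated to 7 as before) and comes back at 9.

- Compound 7 and Mg(O2CCH2CO2CH2CH=CH2)2 in THF at rt (decarboxylative Claisen homologation of an acyl imidazole with a magnesium malonate half-ester) give prop-2-en-1-yl 3-{2-[1,4-bis(methoxymethoxy)naphthalene-2-carbonyl]phenyl}-3-oxopropanoate F7.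
- MgCl2, pyridine and 3-methylbut-2-enoyl chloride in CH2Cl2 at 0 °C (C-acylation of the magnesium chelate) give prop-2-en-1-yl 2-{2-[1,4-bis(methoxymethoxy)naphthalene-2-carbonyl]benzoyl}-5-methyl-3-oxohex-4-enoate F8.
- Pd(OAc)2, PPh3, HCO2H and Et3N in THF at rt remove the ester under neutral conditions and give 9. This is a Tsuji-type deallylation by zerovalent palladium with hydride capture of the allyl group and decarboxylation.

3. Step 4.

The enol oxygen may close onto the dimethyl-substituted enone, or aldol condensation may occur under Lewis-acid activation. Cleavage of the chelated C1 acetal may be incomplete, and air oxidation may occur during work-up.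

The fallback unmasks the ring oxidatively instead of hydrolytically. It sets out from 9 and comes back at 12.

- (NH4)2Ce(NO3)6 (2.0 equiv) in MeCN/H2O at 0 °C for a few minutes (oxidative dealkylation of a hydroquinone diether, much faster than oxidation of a 1,3-diketone) should give 12 directly.
- The cold mixture is run into the acetate buffer of step 5, where the Michael addition and furan closure proceed without current.
- This fallback makes no compound outside the compound list (entry F0).

Further compounds
F1 | step 5 | methyl 2-[1,4-bis(methoxymethoxy)naphthalene-2-carbonyl]benzoate | COCOc1cc(C(=O)c2ccccc2C(=O)OC)c(OCOC)c2ccccc12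
F2 | step 5 | methyl 2-(1,4-dioxo-1,4-dihydronaphthalene-2-carbonyl)benzoate | COC(=O)c1ccccc1C(=O)C1=CC(=O)c2ccccc2C1=O
F3 | step 5 | 4-methyl-2-(trimethylsilyloxy)penta-1,3-diene | C=C(O[Si](C)(C)C)C=C(C)C
F4 | step 5 | methyl 2-[1,4-dihydroxy-3-(4-methyl-2-oxopent-3-en-1-yl)naphthalene-2-carbonyl]benzoate | COC(=O)c1ccccc1C(=O)c1c(CC(=O)C=C(C)C)c(O)c2ccccc2c1O
F5 | step 5 | methyl 2-[5-hydroxy-2-(2-methylprop-1-en-1-yl)naphtho[1,2-b]furan-4-carbonyl]benzoate | COC(=O)c1ccccc1C(=O)c1c(O)c2ccccc2c2oc(C=C(C)C)cc12
F6 | step 5 | 2-[5-hydroxy-2-(2-methylprop-1-en-1-yl)naphtho[1,2-b]furan-4-carbonyl]benzoic acid | OC(=O)c1ccccc1C(=O)c1c(O)c2ccccc2c2oc(C=C(C)C)cc12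
F7 | step 3 | prop-2-en-1-yl 3-{2-[1,4-bis(methoxymethoxy)naphthalene-2-carbonyl]phenyl}-3-oxopropanoate | C=CCOC(=O)CC(=O)c1ccccc1C(=O)c1cc(OCOC)c2ccccc2c1OCOC
F8 | step 3 | prop-2-en-1-yl 2-{2-[1,4-bis(methoxymethoxy)naphthalene-2-carbonyl]benzoyl}-5-methyl-3-oxohex-4-enoate (racemic, enolisable centre) | C=CCOC(=O)C(C(=O)C=C(C)C)C(=O)c1ccccc1C(=O)c1cc(OCOC)c2ccccc2c1OCOC
F0 | step 4 | none | none
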